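**Strategy.** Ring numbering used throughout: C1 quaternary (CH2OH, homofarnesyl), C2 (hydroxypropyl), C3 (alkylidene), C4, C5, C6 (C(CH3)OH). The route reads C3–C6 plus the C6 methyl as a 2-methylfuran, and the C6–OH/C1–CH2OH pair as an aldol. The precursor is an acyclic furyl aldehyde carrying only the C2 stereocentre and an epimeric C1. In one operation, singlet-oxygen dearomatisation unveils a Z-enedione whose C6 ketone is captured by the C1 aldehyde enolate: this closes C1–C6, sets the quaternary C1 and the tertiary carbinol C6, and funnels both C1 epimers into one cyclohexene. The C1 hydroxymethyl later tethers an intramolecular olefination that fixes the Z enal.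

Key step: step 7

Remark: (3E,7E)-homofarnesol is treated as a purchasable building block, so that the chain enters as one unit; otherwise it would be made from (2E,6E)-farnesyl bromide by cyanide displacement and reduction.

Step 1
Reactants: 1 pent-4-en-1-ol
Product: 2 pent-4-en-1-yl pivalate
Conditions: PivCl, pyridine, DMAP (cat.), CH2Cl2, 0 °C to rt
Reagents that add atoms: pivaloyl chloride, CC(C)(C)C(=O)Cl
Why: DMAP-catalysed acylation of a primary alcohol; the pivalate should survive the amide base of step 6 and is removed by the hydride of step 12.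

Step 2
Reactants: 2 pent-4-en-1-yl pivalate; 3 (E)-but-2-enal (crotonaldehyde, excess)
Product: 4 (E)-6-oxohex-4-en-1-yl pivalate
Conditions: second-generation Grubbs catalyst (cat.), CH2Cl2, 40 °C
Reagents that add atoms: none
Why: Olefin cross-metathesis of a terminal alkene with an excess of the enal should give the (E)-enal under thermodynamic control, with loss of propene.

Step 3
Reactants: 4 (E)-6-oxohex-4-en-1-yl pivalate; 5 2-methylfuran
Product: 6 (S)-4-(5-methylfuran-2-yl)-6-oxohexyl pivalate
Conditions: (2R,5R)-5-benzyl-2-tert-butyl-3-methylimidazolidin-4-one·TFA (20 mol%), CHCl3, −40 °C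
Reagents that add atoms: none
Why: Iminium-catalysed Friedel–Crafts alkylation; the benzyl group of the (2R,5R)-imidazolidinone shields one face of the (E)-iminium ion, so that 2-methylfuran should add through its free 5-position to give the (S)-configured centre that becomes C2.

Step 4
Reactants: 6 (S)-4-(5-methylfuran-2-yl)-6-oxohexyl pivalate
Product: 7 N-cyclohexyl aldimine of 6
Conditions: cyclohexylamine, MgSO4, Et2O, 0 °C to rt
Reagents that add atoms: cyclohexylamine, NC1CCCCC1
Why: Condensation with a primary amine gives the aldimine needed for clean α-deprotonation (Stork metalloenamine chemistry); C2 is not acidic and is untouched.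

Step 5
Reactants: 8 (3E,7E)-homofarnesol
Product: 9 (3E,7E)-homofarnesyl iodide
Conditions: I2, PPh3, imidazole, CH2Cl2, 0 °C
Reagents that add atoms: iodine, II
Why: Appel-type iodination of a primary homoallylic alcohol should leave the trisubstituted alkenes and their geometry untouched.

Step 6
Reactants: 7 N-cyclohexyl aldimine of 6; 9 (3E,7E)-homofarnesyl iodide
Product: 11 (4S,8E,12E)-5-formyl-9,13,17-trimethyl-4-(5-methylfuran-2-yl)octadeca-8,12,16-trien-1-yl pivalate (both epimers at C5 of the chain, the future C1), via alkylated aldimine 10 (not isolated)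
Conditions: LiN(i-Pr)2, THF, −78 to 0 °C; 9, DMPU, −78 °C to rt; then aqueous oxalic acid, Et2O, rt
Reagents that add atoms: water, O
Why: Stork metalloenamine alkylation: the lithium aza-enolate is alkylated at the only α-carbon by the primary iodide and the imine is hydrolysed on work-up; the new centre (future C1) is deliberately left as an epimer mixture because step 7 re-planarises it.

Step 7
Reactants: 11 C1-epimeric furyl aldehyde
Product: 14 (1R,2S,6S)-1-formyl-6-hydroxy-6-methyl-3-oxo-2-(3-pivaloyloxypropyl)-1-[(3E,7E)-4,8,12-trimethyltrideca-3,7,11-trienyl]cyclohex-4-ene (ring numbering of the overview; same spatial arrangement at C1, C2 and C6 as the target), via furan endoperoxide 12 (not isolated), via Z-enedione aldehyde 13 (not isolated)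
Conditions: O2, visible light, tetraphenylporphyrin (cat.), CH2Cl2, −78 °C; Me2S, −78 to 0 °C; then LiCl, DBU (cat.), THF, −20 to 0 °C
Reagents that add atoms: dioxygen, O=O
Why: Sensitised singlet oxygen adds [4+2] to the 2,5-dialkylfuran of 11 (expected to be far faster than its ene reaction with the trisubstituted chain alkenes at −78 °C) and Me2S reduces endoperoxide 12 to Z-enedione 13, after which LiCl/DBU enolises the most acidic C–H, the aldehyde α-hydrogen at C1, and the lithium enolate adds to the C6 methyl ketone. The closest known reactions are the photooxygenation of 2,5-disubstituted furans to cis-enediones and the base-mediated intramolecular aldol of keto aldehydes. The ring closes by C1–C6 bond formation in a 6-(enolexo)-exo-trig aldol, helped because the cis C4=C5 bond holds C6 next to C1 and because C5, being vinylic, cannot enolise towards the aldehyde. The new quaternary C1 is controlled by the C2 stereocentre: both C1 epimers of 11 give the same planar (E)-enolate, and in the half-chair transition state the C2 side chain should lie pseudo-equatorial and eclipsed with the enolate C–H (minimal allylic 1,3-strain), which places the enolate carbon pseudo-axial, the homofarnesyl group pseudo-equatorial and the formyl group cis to the C2 side chain. The new carbinol C6 is controlled by lithium chelation of the enolate and ketone oxygens in a closed Zimmerman–Traxler-type array, which should deliver the hydroxyl cis to the formyl group and the methyl cis to the homofarnesyl group. The step needs chemoselectivity (furan over chain alkenes; C1 enolate over the ketone enolates at C2 and at the C6 methyl, whose five-membered aldol closures are the side reactions) and diastereoselectivity; the first is secured by the reactivity of the furan, the higher acidity of the aldehyde α-hydrogen and the low temperature, the second by the C2 centre and the lithium template.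

Step 8
Reactants: 14 aldol cyclohexenone aldehyde
Product: 15 (1S,2S,6S)-6-hydroxy-1-(hydroxymethyl)-6-methyl-3-oxo-2-(3-pivaloyloxypropyl)-1-[(3E,7E)-4,8,12-trimethyltrideca-3,7,11-trienyl]cyclohex-4-ene
Conditions: Me4NBH(OAc)3, MeCN/AcOH, −20 °C
Reagents that add atoms: none
Why: Hydroxyl-directed triacetoxyborohydride reduction (Saksena–Evans type) should deliver hydride to the aldehyde held cis to the C6 hydroxyl and leave the enone alone; it also closes off the retro-aldol pathway.

Step 9
Reactants: 15 diol enone
Product: 16 (1S,2S,6S)-6-hydroxy-1-(hydroxymethyl)-6-methyl-3-oxo-2-(3-pivaloyloxypropyl)-1-[(3E,7E)-4,8,12-trimethyltrideca-3,7,11-trienyl]cyclohexane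
Conditions: [(Ph3P)CuH]6, H2O, THF/benzene, rt
Reagents that add atoms: none
Why: Copper hydride conjugate reduction should reduce the enone C4=C5 bond chemoselectively in the presence of the isolated trisubstituted alkenes; the copper enolate is protonated by water.

Step 10
Reactants: 16 diol ketone; 17 2-(diethoxyphosphoryl)propanoic acid
Product: 18 phosphonate ester of 16 at the C1 hydroxymethyl oxygen, (1S,2S,6S)
Conditions: EDC·HCl, DMAP (cat.), CH2Cl2, 0 °C to rt
Reagents that add atoms: none
Why: Carbodiimide esterification should acylate only the primary alcohol; the tertiary C6 hydroxyl does not compete.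

Step 11
Reactants: 18 phosphonate ester
Product: 19 bridged unsaturated lactone, a 3-oxabicyclo[4.3.1]dec-5-en-4-one in which CH2–O–C(=O)–C(CH3)= links C1 to C3, (1S,2R,6S) in ring numbering, ester carbonyl cis to C2
Conditions: LiCl, DBU, MeCN, high dilution, rt to 50 °C
Reagents that add atoms: none
Why: Intramolecular Horner–Wadsworth–Emmons reaction under LiCl/amine soft-enolisation conditions; because the phosphonate is delivered from the C1 hydroxymethyl, the ester carbonyl can only end up cis to C2 (the other geometry would be a trans alkene in a seven-membered ring), which fixes the tetrasubstituted alkene geometry; intramolecular Wittig-type olefination is an established entry to bridged, bridgehead-type alkenes.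

Step 12
Reactants: 19 bridged unsaturated lactone
Product: 20 target, (2Z)-2-[(2R,3S,4S)-4-hydroxy-3-(hydroxymethyl)-2-(3-hydroxypropyl)-4-methyl-3-[(3E,7E)-4,8,12-trimethyltrideca-3,7,11-trienyl]cyclohexylidene]propanal
Conditions: i-Bu2AlH (excess), CH2Cl2, −78 °C; aqueous potassium sodium tartrate
Reagents that add atoms: none
Why: At −78 °C i-Bu2AlH should reduce the lactone only to the aluminium lactol, which opens on work-up to the C1 hydroxymethyl group and the Z enal, and it cleaves the pivalate in the same operation.

**Compound list**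

1 | pent-4-en-1-ol | C=CCCCO | starting material
2 | pent-4-en-1-yl pivalate | C=CCCCOC(=O)C(C)(C)C | intermediate
3 | (E)-but-2-enal (crotonaldehyde) | C/C=C/C=O | starting material
4 | (E)-6-oxohex-4-en-1-yl pivalate | O=C/C=C/CCCOC(=O)C(C)(C)C | intermediate
5 | 2-methylfuran | Cc1ccco1 | starting material
6 | (S)-4-(5-methylfuran-2-yl)-6-oxohexyl pivalate | O=CC[C@H](CCCOC(=O)C(C)(C)C)c1ccc(C)o1 | intermediate
7 | (S,E)-6-(cyclohexylimino)-4-(5-methylfuran-2-yl)hexyl pivalate | C1CCCCC1/N=C/C[C@H](CCCOC(=O)C(C)(C)C)c1ccc(C)o1 | intermediate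
8 | (3E,7E)-4,8,12-trimethyltrideca-3,7,11-trien-1-ol (homofarnesol) | CC(C)=CCC/C(C)=C/CC/C(C)=C/CCO | starting material
9 | (3E,7E)-1-iodo-4,8,12-trimethyltrideca-3,7,11-triene (homofarnesyl iodide) | CC(C)=CCC/C(C)=C/CC/C(C)=C/CCI | intermediate
10 | C1-alkylated N-cyclohexyl aldimine (C1 epimers), not isolated | CC(C)=CCC/C(C)=C/CC/C(C)=C/CCC(/C=N/C1CCCCC1)[C@H](CCCOC(=O)C(C)(C)C)c1ccc(C)o1 | intermediate
11 | (4S,8E,12E)-5-formyl-9,13,17-trimethyl-4-(5-methylfuran-2-yl)octadeca-8,12,16-trien-1-yl pivalate (C1 epimers) | CC(C)=CCC/C(C)=C/CC/C(C)=C/CCC(C=O)[C@H](CCCOC(=O)C(C)(C)C)c1ccc(C)o1 | intermediate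
12 | furan endoperoxide of 11 (4-methyl-2,3,7-trioxabicyclo[2.2.1]hept-5-en-1-yl in place of the furyl group), not isolated | CC(C)=CCC/C(C)=C/CC/C(C)=C/CCC(C=O)[C@H](CCCOC(=O)C(C)(C)C)C12OOC(C)(O1)C=C2 | intermediate
13 | Z-enedione aldehyde (C3 ketone, cis C4=C5, C6 methyl ketone; C2 S, C1 epimers), not isolated | CC(C)=CCC/C(C)=C/CC/C(C)=C/CCC(C=O)[C@H](CCCOC(=O)C(C)(C)C)C(=O)/C=C\C(C)=O | intermediate
14 | (1R,2S,6S)-1-formyl-6-hydroxy-6-methyl-3-oxo-2-(3-pivaloyloxypropyl)-1-(homofarnesyl)cyclohex-4-ene | CC(C)=CCC/C(C)=C/CC/C(C)=C/CC[C@@]1(C=O)[C@H](CCCOC(=O)C(C)(C)C)C(=O)C=C[C@]1(C)O | intermediate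
15 | (1S,2S,6S)-6-hydroxy-1-(hydroxymethyl)-6-methyl-3-oxo-2-(3-pivaloyloxypropyl)-1-(homofarnesyl)cyclohex-4-ene | CC(C)=CCC/C(C)=C/CC/C(C)=C/CC[C@@]1(CO)[C@H](CCCOC(=O)C(C)(C)C)C(=O)C=C[C@]1(C)O | intermediate
16 | (1S,2S,6S)-6-hydroxy-1-(hydroxymethyl)-6-methyl-3-oxo-2-(3-pivaloyloxypropyl)-1-(homofarnesyl)cyclohexane | CC(C)=CCC/C(C)=C/CC/C(C)=C/CC[C@@]1(CO)[C@H](CCCOC(=O)C(C)(C)C)C(=O)CC[C@]1(C)O | intermediate
17 | 2-(diethoxyphosphoryl)propanoic acid | CCOP(=O)(OCC)C(C)C(=O)O | starting material
18 | 2-(diethoxyphosphoryl)propanoate ester of 16 at the C1 hydroxymethyl group, (1S,2S,6S) | CC(C)=CCC/C(C)=C/CC/C(C)=C/CC[C@@]1(COC(=O)C(C)P(=O)(OCC)OCC)[C@H](CCCOC(=O)C(C)(C)C)C(=O)CC[C@]1(C)O | intermediate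
19 | bridged lactone: 9-hydroxy-5,9-dimethyl-1-(homofarnesyl)-10-(3-pivaloyloxypropyl)-3-oxabicyclo[4.3.1]dec-5-en-4-one, (1S,2R,6S) in ring numbering of the overview | CC(C)=CCC/C(C)=C/CC/C(C)=C/CC[C@]12COC(=O)/C(C)=C(/CC[C@]1(C)O)[C@H]2CCCOC(=O)C(C)(C)C | intermediate
20 | (2Z)-2-[(2R,3S,4S)-4-hydroxy-3-(hydroxymethyl)-2-(3-hydroxypropyl)-4-methyl-3-[(3E,7E)-4,8,12-trimethyltrideca-3,7,11-trienyl]cyclohexylidene]propanal | CC(C)=CCC/C(C)=C/CC/C(C)=C/CC[C@@]1(CO)[C@H](CCCO)/C(=C(/C)C=O)CC[C@]1(C)O | target

**Step count.** Total: 12 steps. Longest linear sequence: 11 steps (steps 1–4 and 6–12; step 5 is a one-step side branch).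

**Steps most likely to fail**

Step 7. Three processes may go wrong. Irradiation past furan consumption may start ene oxidation of the chain alkenes. The base may isomerise the Z-enedione to the E isomer, or enolise a ketone and close a five-membered ring. Facial selectivity at C1 may be poor, or C2 may epimerise next to the C3 ketone. The fallback fixes the nucleophile before the furan is opened and avoids base. It sets out from 11, which is converted with TBSOTf and Et3N into its tert-butyldimethylsilyl enol ether F1. Photooxygenation and Me2S reduction as before give the Z-enedione silyl enol ether F2. MgBr2·OEt2 in CH2Cl2 at −78 to −20 °C then triggers a chelated intramolecular Mukaiyama aldol, and aqueous work-up returns the route at 14.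

Step 11. Closure to a strained bridgehead-type alkene may be slow. Oligomerisation, reversal of the phosphonate addition, or base epimerisation at C2 of the ketone may then compete. The fallback separates C–C bond formation from alkene formation. It sets out from 16, which is acylated at the primary hydroxyl with 2-bromopropanoyl bromide and pyridine to give bromo ester F3. SmI2 in THF at −78 °C effects an intramolecular Reformatsky addition to the C3 ketone, giving the unstrained bridged β-hydroxy lactone F4. Dehydration towards the conjugated position with Martin sulfurane returns the route at 19.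

Step 12. The aluminium lactol may open in the flask and be reduced further, or the pivalate may be cleaved incompletely. The fallback sets out from 19, which is reduced exhaustively with excess i-Bu2AlH at −78 to 0 °C to the allylic tetraol F5. MnO2 in CH2Cl2 then oxidises only the allylic primary alcohol and returns the route at 20.

**Further compounds**

F1 | step 7 | tert-butyldimethylsilyl enol ether of 11 (E/Z mixture at the enol ether) | CC(C)=CCC/C(C)=C/CC/C(C)=C/CCC(=CO[Si](C)(C)C(C)(C)C)[C@H](CCCOC(=O)C(C)(C)C)c1ccc(C)o1
F2 | step 7 | Z-enedione silyl enol ether | CC(C)=CCC/C(C)=C/CC/C(C)=C/CCC(=CO[Si](C)(C)C(C)(C)C)[C@H](CCCOC(=O)C(C)(C)C)C(=O)/C=C\C(C)=O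
F3 | step 11 | 2-bromopropanoate ester of 16 at the C1 hydroxymethyl group | CC(C)=CCC/C(C)=C/CC/C(C)=C/CC[C@@]1(COC(=O)C(C)Br)[C@H](CCCOC(=O)C(C)(C)C)C(=O)CC[C@]1(C)O
F4 | step 11 | bridged β-hydroxy lactone (saturated analogue of 19 with a hydroxyl at C3) | CC(C)=CCC/C(C)=C/CC/C(C)=C/CC[C@]12COC(=O)C(C)C(O)(CC[C@]1(C)O)[C@H]2CCCOC(=O)C(C)(C)C
F5 | step 12 | allylic tetraol (target with CH2OH in place of CHO) | CC(C)=CCC/C(C)=C/CC/C(C)=C/CC[C@@]1(CO)[C@H](CCCO)/C(=C(/C)CO)CC[C@]1(C)O
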